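**Retrosynthetic overview**
1. Target 17 ⇐ methyl ester 16 ⇐ C3–CH2 bond: silyl ketene acetal onto the peroxycarbenium ion of 3‑methoxy‑1,2‑dioxane 15 (sets C3).
2. 15 ⇐ lactol 12: perhydrolytic ring expansion, oxolane → 1,2‑dioxane, through the C6 allyl cation (sets C6).
3. 12 ⇐ diene 8 + butanal 9 + water: key radical three‑component coupling; an enamine radical cation adds to the diene (C4–C5 bond, C4 set by the catalyst) and oxidative capture closes the oxolane.
4. 8 ⇐ alkyne 5 + 2‑bromobut‑1‑ene 6 (carboalumination/cross‑coupling, E alkene); 5 ⇐ ketone 3 ⇐ enone 1 + butyl Grignard 2 (asymmetric conjugate addition, C10).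
5. Ring order: oxolane (step 4), then the 1,2‑dioxane (step 5); there is no other ring.

Assumption 1: locants follow the dioxane numbering O1–O2–C3(CH2CO2H)–C4(Et)–C5–C6(Et)(alkenyl), with side chain C7=C8(CH3)–C9–C10(Et)(Bu); the target is (3R,4R,6R,7E,10S).
Assumption 2: the sense of induction of each chiral catalyst is taken from its accepted facial model; if a catalyst gives the opposite sense in practice, its mirror image is used and nothing else changes.

**Step 1**
Reactants: 1 (E)-hex-3-en-2-one; 2 n-butylmagnesium bromide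
Product: 3 (S)-4-ethyloctan-2-one
Conditions: CuBr·SMe2 (5 mol %), (R)-1-[(SP)-2-(diphenylphosphino)ferrocenyl]ethyldicyclohexylphosphine (6 mol %), t-BuOMe, −75 °C; then 1 M HCl
Reagents that add atoms: none
Why: Copper-catalysed asymmetric conjugate addition of a Grignard reagent to a linear enone (Feringa type), in which the monovalent-copper/ferrocenyl diphosphine complex delivers butyl to one enone face and sets the remote stereocentre C10 as S (about 90% ee expected).

**Step 2**
Reactants: 3 (S)-4-ethyloctan-2-one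
Product: 5 (S)-4-ethyloct-1-yne, via enol phosphate 4 (not isolated)
Conditions: LiN(iPr)2 (1.05 equiv), THF, −78 °C; ClP(O)(OEt)2, −78 °C to rt; LiN(iPr)2 (2.3 equiv), −78 °C to rt; H2O
Reagents that add atoms: none
Why: Negishi conversion of a methyl ketone into a terminal alkyne (kinetic deprotonation at CH3, O-phosphorylation, base-induced elimination of diethyl phosphate), which leaves the β-stereocentre untouched.

**Step 3**
Reactants: 5 (S)-4-ethyloct-1-yne; 6 2-bromobut-1-ene
Product: 8 (3E,6S)-2,6-diethyl-4-methyldeca-1,3-diene, via alkenylalane 7 (not isolated)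
Conditions: AlMe3 (2 equiv), Cp2ZrCl2 (10 mol %), CH2Cl2, 0 °C to rt; then 6, ZnCl2 (20 mol %), Pd(PPh3)4 (3 mol %), THF, rt; 1 M HCl
Reagents that add atoms: trimethylaluminium, C[Al](C)C
Why: Zirconium-catalysed syn-carboalumination (Negishi) puts methyl on the internal carbon and aluminium cis to it on the terminal carbon, and zerovalent-palladium cross-coupling with zinc cocatalysis proceeds with retention, so the trisubstituted alkene is formed as the E isomer only.

**Step 4 (key step)**
Reactants: 8 (3E,6S)-2,6-diethyl-4-methyldeca-1,3-diene; 9 butanal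
Product: 12 (3R)-3,5-diethyl-5-[(1E,4S)-4-ethyl-2-methyloct-1-en-1-yl]oxolan-2-ol, via C6 nitrate ester 10 (not isolated), via C8 nitrate ester 11 (not isolated)
Conditions: 9 (2 equiv), (2S,5S)-5-benzyl-2-tert-butyl-3-methylimidazolidin-4-one·CF3CO2H (20 mol %), (NH4)2Ce(NO3)6 (2.5 equiv), NaHCO3 (3 equiv), H2O (3 equiv), DME, −20 °C, 24 h; then H2O/acetone, NaHCO3, rt
Reagents that add atoms: water, O
Why: Proposed new method: SOMO-type organocatalysis extended to a three-component carbo-oxygenation, in which tetravalent cerium oxidises the catalyst-bound enamine of 9 to a 3π-electron radical cation that adds through its unshielded face (setting C4 as R) to the unhindered CH2 terminus of diene 8 to forge the C4–C5 bond, a second tetravalent cerium oxidises the tetrasubstituted allyl radical to the allyl cation (the preformed E alkene is kept), nitrate captures it at either terminus (10, 11), and buffered solvolysis funnels both nitrates through the same cation to the only five-membered hemiacetal possible, lactol 12 (C6–O bond formed regioselectively by ring size, C6 and C2 still epimeric mixtures); the closest known reactions are the organo-SOMO carbo-oxidation of styrenes with nitrate capture and the SOMO α-allylation and α-enolation of aldehydes.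

**Step 5**
Reactants: 12 (3R)-3,5-diethyl-5-[(1E,4S)-4-ethyl-2-methyloct-1-en-1-yl]oxolan-2-ol
Product: 15 (4R,6R)-4,6-diethyl-6-[(1E,4S)-4-ethyl-2-methyloct-1-en-1-yl]-3-methoxy-1,2-dioxane, via hydroperoxyoxolane 13 (not isolated), via dioxanol 14 (not isolated)
Conditions: anhydrous H2O2 in Et2O (4 equiv), PPTS (10 mol %), 4 Å MS, 0 °C; aqueous wash, dry; BF3·OEt2 (20 mol %), CH2Cl2, −30 °C; then MeOH (10 equiv), −30 to 0 °C; chromatography
Reagents that add atoms: hydrogen peroxide, OO; methanol, CO
Why: Proposed new method: anomeric perhydrolysis gives hydroperoxide 13, then, with no external nucleophile present, Lewis acid ionises the tertiary allylic C6–O bond of the oxolane to the tetrasubstituted allyl cation, which is recaptured by the distal peroxide oxygen through a six-membered chair (closure at C8 would need an eight-membered ring; relief of oxolane strain drives the ring expansion) with 4-ethyl equatorial and the rigid alkenyl arm equatorial over the smaller axial ethyl at C6, so that the 6R epimer is expected as the major one (modest, about 2–3:1; the 6S epimer is separated here and recycled because the epimers interconvert through the cation), and methanol caps hemiperacetal 14 as the methyl peroxyacetal; the closest known reactions are acid-catalysed perhydrolysis of lactols, acetals and tertiary allylic alcohols and the intramolecular capture of carbocations by hydroperoxides or silyl peroxides.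

**Step 6**
Reactants: 15 (4R,6R)-4,6-diethyl-6-[(1E,4S)-4-ethyl-2-methyloct-1-en-1-yl]-3-methoxy-1,2-dioxane
Product: 16 methyl 2-[(3R,4R,6R)-4,6-diethyl-6-[(1E,4S)-4-ethyl-2-methyloct-1-en-1-yl]-1,2-dioxan-3-yl]acetate
Conditions: tert-butyl[(1-methoxyethenyl)oxy]dimethylsilane (2.5 equiv), Me3SiOTf (0.3 equiv), CH2Cl2, −78 °C; NaHCO3
Reagents that add atoms: tert-butyl[(1-methoxyethenyl)oxy]dimethylsilane, C=C(OC)O[Si](C)(C)C(C)(C)C
Why: Mukaiyama-type alkylation of a cyclic peroxycarbenium ion (known substitution chemistry of monoperoxyacetals), in which the silyl triflate ionises only the exocyclic methoxy group and the ketene acetal attacks axially on the half-chair that keeps 4-ethyl pseudo-equatorial and 6-ethyl axial, that is anti to the axial 6-ethyl and cis to 4-ethyl, which sets C3 as R (3,4-cis).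

**Step 7**
Reactants: 16 methyl 2-[(3R,4R,6R)-4,6-diethyl-6-[(1E,4S)-4-ethyl-2-methyloct-1-en-1-yl]-1,2-dioxan-3-yl]acetate
Product: 17 2-[(3R,4R,6R)-4,6-diethyl-6-[(1E,4S)-4-ethyl-2-methyloct-1-en-1-yl]-1,2-dioxan-3-yl]acetic acid
Conditions: LiOH·H2O (3 equiv), THF/H2O 3:1, 0 °C to rt; 1 M HCl to pH 3
Reagents that add atoms: lithium hydroxide, [Li+].[OH-]
Why: Mild saponification of the methyl ester, the usual way to free 1,2-dioxane-3-acetic acids of this family, which touches neither the peroxide nor any stereocentre.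

**Compound list**
1 | (E)-hex-3-en-2-one | CC(=O)/C=C/CC | starting material
2 | n-butylmagnesium bromide | CCCC[Mg]Br | starting material
3 | (S)-4-ethyloctan-2-one | CCCC[C@H](CC)CC(C)=O | intermediate
4 | diethyl (4S)-4-ethyloct-1-en-2-yl phosphate | CCCC[C@H](CC)CC(=C)OP(=O)(OCC)OCC | intermediate
5 | (S)-4-ethyloct-1-yne | CCCC[C@H](CC)CC#C | intermediate
6 | 2-bromobut-1-ene | C=C(Br)CC | starting material
7 | [(1E,4S)-4-ethyl-2-methyloct-1-en-1-yl]dimethylaluminium | CCCC[C@H](CC)C/C(C)=C/[Al](C)C | intermediate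
8 | (3E,6S)-2,6-diethyl-4-methyldeca-1,3-diene | CCCC[C@H](CC)C/C(C)=C/C(=C)CC | intermediate
9 | butanal | CCCC=O | starting material
10 | (2R,5E,8S)-2,4,8-triethyl-6-methyl-4-(nitrooxy)dodec-5-enal (both C4 epimers) | CCCC[C@H](CC)C/C(C)=C/C(CC)(O[N+](=O)[O-])C[C@@H](CC)C=O | intermediate
11 | (2R,8S)-2,4,8-triethyl-6-methyl-6-(nitrooxy)dodec-4-enal (allylic regioisomer of 10) | CCCC[C@H](CC)CC(C)(O[N+](=O)[O-])C=C(CC)C[C@@H](CC)C=O | intermediate
12 | (3R)-3,5-diethyl-5-[(1E,4S)-4-ethyl-2-methyloct-1-en-1-yl]oxolan-2-ol (epimers at C2 and C5) | CCCC[C@H](CC)C/C(C)=C/C1(CC)C[C@@H](CC)C(O)O1 | intermediate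
13 | (3R)-3,5-diethyl-5-[(1E,4S)-4-ethyl-2-methyloct-1-en-1-yl]-2-hydroperoxyoxolane | CCCC[C@H](CC)C/C(C)=C/C1(CC)C[C@@H](CC)C(OO)O1 | intermediate
14 | (4R,6R)-4,6-diethyl-6-[(1E,4S)-4-ethyl-2-methyloct-1-en-1-yl]-1,2-dioxan-3-ol | CCCC[C@H](CC)C/C(C)=C/[C@@]1(CC)C[C@@H](CC)C(O)OO1 | intermediate
15 | (4R,6R)-4,6-diethyl-6-[(1E,4S)-4-ethyl-2-methyloct-1-en-1-yl]-3-methoxy-1,2-dioxane | CCCC[C@H](CC)C/C(C)=C/[C@@]1(CC)C[C@@H](CC)C(OC)OO1 | intermediate
16 | methyl 2-[(3R,4R,6R)-4,6-diethyl-6-[(1E,4S)-4-ethyl-2-methyloct-1-en-1-yl]-1,2-dioxan-3-yl]acetate | CCCC[C@H](CC)C/C(C)=C/[C@@]1(CC)C[C@@H](CC)[C@@H](CC(=O)OC)OO1 | intermediate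
17 | 2-[(3R,4R,6R)-4,6-diethyl-6-[(1E,4S)-4-ethyl-2-methyloct-1-en-1-yl]-1,2-dioxan-3-yl]acetic acid | CCCC[C@H](CC)C/C(C)=C/[C@@]1(CC)C[C@@H](CC)[C@@H](CC(=O)O)OO1 | target

**Totals**
Total step count: 7. Longest linear sequence: 7 (fully linear from 1; 6 and 9 enter as building blocks).

**Steps most likely to fail, with fallbacks**

Step 4. A 1,3-diene has not been used as the acceptor in this radical coupling, and nitrate captured at C8 can erode the C7=C8 geometry when that isomer re-ionises. The fallback is a stepwise, regiospecific assembly that sets out from butanal 9 and alkyne 5 and comes back at lactol 12. Visible-light photoredox organocatalytic α-alkylation of 9 with 1-bromobutan-2-one (Ru(bpy)3Cl2 with divalent ruthenium, (2R,5S)-2-tert-butyl-3,5-dimethylimidazolidin-4-one triflate salt, 2,6-lutidine, DMF) gives (R)-2-ethyl-4-oxohexanal F1. HC(OMe)3/MeOH with catalytic Bu4NBr3 acetalises only the aldehyde and gives (5R)-5-(dimethoxymethyl)heptan-3-one F2. Alkyne 5 is carboaluminated as in step 3 and alane 7 is quenched with I2 to give (1E,4S)-4-ethyl-1-iodo-2-methyloct-1-ene F3. Iodine–lithium exchange (t-BuLi, Et2O, −78 °C) gives [(1E,4S)-4-ethyl-2-methyloct-1-en-1-yl]lithium F4, which adds to the ketone of F2 to give, after a water quench, (2R,5E,8S)-2,4,8-triethyl-1,1-dimethoxy-6-methyldodec-5-en-4-ol F5. PPTS in wet acetone frees the aldehyde, which closes to 12 with the C6–O bond placed unambiguously.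

Step 5. The acid may trigger Hock-type cleavage, C6 may form with little selectivity, and long exposure could erode C4 or the alkene geometry. The fallback leaves the cationic manifold for radical oxygen capture and peroxy-Michael closure; it sets out from lactol 12 and comes back at ester 16, so steps 5 and 6 are bypassed. Ph3P=CHCO2Me (toluene, 60 °C) opens 12 to methyl (2E,4R,7E,10S)-4,6,10-triethyl-6-hydroxy-8-methyltetradeca-2,7-dienoate F6. Catalytic PPTS with 4 Å sieves dehydrates the tertiary allylic alcohol to methyl (2E,4R,7E,10S)-4,10-diethyl-6-ethylidene-8-methyltetradeca-2,7-dienoate F7 (with its 5-ene isomer, which gives the same allyl radical). Mukaiyama–Isayama hydroperoxysilylation (Co(acac)2 with divalent cobalt, O2, Et3SiH, ClCH2CH2Cl) gives methyl (2E,4R,7E,10S)-4,6,10-triethyl-8-methyl-6-[(triethylsilyl)peroxy]tetradeca-2,7-dienoate F8; the C8 regioisomer cannot cyclise and is removed. Bu4NF, then Et2NH in CF3CH2OH, removes silicon and closes the ring by intramolecular peroxy-Michael addition to give 16 after separation of diastereomers.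

Step 6. The Lewis acid may ionise the tertiary allylic C6–O bond, or the 3,4-cis selectivity may fall short. The fallback uses no Lewis acid; it sets out from dioxanol 14 (isolated from step 5 by leaving out the methanol) and comes back at 16. Masamune–Roush olefination ((MeO)2P(O)CH2CO2Me, LiCl, iPr2NEt, MeCN) of the ring-opened hydroperoxy aldehyde form of 14 gives methyl (2E,4R,6R,7E,10S)-4,6,10-triethyl-6-hydroperoxy-8-methyltetradeca-2,7-dienoate F9. Et2NH in CF3CH2OH closes it by peroxy-Michael addition to 16, with the 3,4-trans isomer separated.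

**Further compounds**
F1 | step 4 | (R)-2-ethyl-4-oxohexanal | CCC(=O)C[C@@H](CC)C=O
F2 | step 4 | (5R)-5-(dimethoxymethyl)heptan-3-one | CCC(=O)C[C@@H](CC)C(OC)OC
F3 | step 4 | (1E,4S)-4-ethyl-1-iodo-2-methyloct-1-ene | CCCC[C@H](CC)C/C(C)=C/I
F4 | step 4 | [(1E,4S)-4-ethyl-2-methyloct-1-en-1-yl]lithium | CCCC[C@H](CC)C/C(C)=C/[Li]
F5 | step 4 | (2R,5E,8S)-2,4,8-triethyl-1,1-dimethoxy-6-methyldodec-5-en-4-ol | CCCC[C@H](CC)C/C(C)=C/C(O)(CC)C[C@@H](CC)C(OC)OC
F6 | step 5 | methyl (2E,4R,7E,10S)-4,6,10-triethyl-6-hydroxy-8-methyltetradeca-2,7-dienoate | CCCC[C@H](CC)C/C(C)=C/C(O)(CC)C[C@@H](CC)/C=C/C(=O)OC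
F7 | step 5 | methyl (2E,4R,7E,10S)-4,10-diethyl-6-ethylidene-8-methyltetradeca-2,7-dienoate | CCCC[C@H](CC)C/C(C)=C/C(=CC)C[C@@H](CC)/C=C/C(=O)OC
F8 | step 5 | methyl (2E,4R,7E,10S)-4,6,10-triethyl-8-methyl-6-[(triethylsilyl)peroxy]tetradeca-2,7-dienoate | CCCC[C@H](CC)C/C(C)=C/C(CC)(OO[Si](CC)(CC)CC)C[C@@H](CC)/C=C/C(=O)OC
F9 | step 6 | methyl (2E,4R,6R,7E,10S)-4,6,10-triethyl-6-hydroperoxy-8-methyltetradeca-2,7-dienoate | CCCC[C@H](CC)C/C(C)=C/[C@@](OO)(CC)C[C@@H](CC)/C=C/C(=O)OC
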